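**Assumption:** the target has no stereocentres (it is achiral), so no stereocontrol is needed. Intermediate 10 is used as a racemic diastereomer mixture whose stereocentres are erased on aromatisation.

## Retrosynthetic overview

1. Target ⇐ global hydrogenolysis of a tetrabenzyl-protected tridepside (three ArO–Bn, one CO2Bn).
2. A–B depside C(aryl)–O bond ⇐ Ni/photosensitised O-arylation of the hindered ring-A acid with a ring-B aryl bromide already carrying ring C. The bromide site is fixed by sterically controlled Ir-catalysed C–H borylation of a 2-methoxy-6-methylbenzoate, then bromodeboronation.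
3. B–C ester ⇐ acylation of the 4-OH of benzyl orsellinate with the ring-B bromo acid.
4. Ring A ⇐ orsellinate core by C5 bromination and Pd-catalysed hydroxylation/benzylation.
5. Ring formation: rings A and C come from one arene-forming self-condensation of methyl acetoacetate (methyl orsellinate). Ring B comes from a separate annulation of methyl acetoacetate with crotonaldehyde plus aromatisation. No rings are formed afterwards.

## Route

### Rings A and C

**Step 1**
Reactants: 1, methyl acetoacetate (2 equiv)
Product: 2, methyl orsellinate (methyl 2,4-dihydroxy-6-methylbenzoate)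
Conditions: NaH (1.0 equiv), THF, 0 °C; n-BuLi (1.0 equiv), −78 °C → rt, then reflux; aq. HCl
Reagents that add atoms: none
Why: Dianion self-condensation (Claisen) gives methyl 3,5,7-trioxooctanoate, which undergoes intramolecular aldol condensation and aromatisation (biomimetic polyketide cyclisation) to the orsellinate.

**Step 2**
Reactants: 2, methyl orsellinate
Product: 3, orsellinic acid (2,4-dihydroxy-6-methylbenzoic acid)
Conditions: KOH (5 equiv), DMSO/H2O 4:1, 80 °C, N2; cold 2 M HCl to pH 2 at 0 °C, no heating of the free acid
Reagents that add atoms: potassium hydroxide, [K+].[OH-]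
Why: Saponification of a hindered ester; the product is stable as its salt, and cold acidification avoids decarboxylation to orcinol.

**Step 3**
Reactants: 3, orsellinic acid
Product: 4, benzyl orsellinate (benzyl 2,4-dihydroxy-6-methylbenzoate)
Conditions: BnBr (1.05 equiv), KHCO3 (1.1 equiv), DMF, rt
Reagents that add atoms: benzyl bromide, BrCc1ccccc1
Why: Bicarbonate deprotonates only the carboxylic acid, so SN2 O-alkylation gives the benzyl ester and leaves both phenols free.

**Step 4**
Reactants: 3, orsellinic acid
Product: 5, benzyl 2,4-bis(benzyloxy)-6-methylbenzoate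
Conditions: BnBr (3.5 equiv), K2CO3 (4 equiv), DMF, rt 2 h then 60 °C
Reagents that add atoms: benzyl bromide, BrCc1ccccc1
Why: Carboxylate alkylation at rt removes the decarboxylation risk, then Williamson etherification at 60 °C benzylates both phenols, including the chelated 2-OH.

**Step 5**
Reactants: 5, benzyl 2,4-bis(benzyloxy)-6-methylbenzoate
Product: 6, benzyl 4,6-bis(benzyloxy)-3-bromo-2-methylbenzoate (Br at C5 of the orsellinate, between the 4-OBn and the methyl)
Conditions: NBS (1.05 equiv), MeCN, 0 °C → rt, dark
Reagents that add atoms: N-bromosuccinimide, O=C1CCC(=O)N1Br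
Why: Electrophilic aromatic bromination goes para to the 2-OBn and ortho to the 4-OBn; the position between the two benzyloxy groups is disfavoured, as in 3,5-dialkoxytoluenes.

**Step 6**
Reactants: 6, aryl bromide
Product: 7, benzyl 3,4,6-tris(benzyloxy)-2-methylbenzoate (= benzyl 2,4,5-tris(benzyloxy)-6-methylbenzoate)
Conditions: Pd2(dba)3 (2 mol %), tBuXPhos (8 mol %), KOH (3 equiv), 1,4-dioxane/H2O 1:1, 100 °C, Ar; then, same pot, BnBr (3 equiv), n-Bu4NBr (10 mol %), 60 °C
Reagents that add atoms: potassium hydroxide, [K+].[OH-]; benzyl bromide, BrCc1ccccc1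
Why: Pd-catalysed C–O coupling of an aryl bromide with hydroxide (Buchwald-type hydroxylation, tolerant of ortho substituents) gives the air-sensitive phenoxide, which is benzylated in situ; any ester cleaved by KOH is re-formed as the same benzyl ester, so one product results.

**Step 7**
Reactants: 7, benzyl ester
Product: 8, 3,4,6-tris(benzyloxy)-2-methylbenzoic acid (ring-A acid)
Conditions: KOH (6 equiv), DMSO/H2O 9:1, 90 °C; 1 M HCl
Reagents that add atoms: potassium hydroxide, [K+].[OH-]
Why: Forcing saponification of a di-ortho-substituted benzoate in aqueous DMSO; benzyl ethers are inert.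

### Ring B

**Step 8**
Reactants: 1, methyl acetoacetate; 9, (E)-crotonaldehyde
Product: 10, methyl 6-methyl-2-oxocyclohex-3-ene-1-carboxylate (racemic, cis/trans mixture)
Conditions: NaOMe (0.1 equiv), MeOH, 0 °C → rt; then dry HCl, 0 °C → rt
Reagents that add atoms: none
Why: Michael addition of the acetoacetate α-carbon to the enal, then intramolecular aldol condensation of the methyl ketone onto the aldehyde (Robinson-type annulation); the stereocentres are irrelevant.

**Step 9**
Reactants: 10, cyclohexenone β-keto ester
Product: 11, methyl 2-hydroxy-6-methylbenzoate (methyl 6-methylsalicylate)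
Conditions: Br2 (1.0 equiv), AcOH, 10 °C → rt; then 90 °C (−2 HBr)
Reagents that add atoms: none
Why: α-Bromination of the β-keto ester, dehydrobromination and dienone–phenol tautomerisation aromatise the ring (bromination–dehydrobromination).

**Step 10**
Reactants: 11, methyl 6-methylsalicylate
Product: 12, methyl 2-methoxy-6-methylbenzoate
Conditions: MeI (1.5 equiv), K2CO3 (2 equiv), DMF, 50 °C
Reagents that add atoms: iodomethane, CI
Why: Williamson O-methylation installs the ring-B methoxy group with no need to differentiate two phenols.

**Step 11**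
Reactants: 12, methyl 2-methoxy-6-methylbenzoate
Product: 13, methyl 2-methoxy-6-methyl-4-(4,4,5,5-tetramethyl-1,3,2-dioxaborolan-2-yl)benzoate
Conditions: [Ir(OMe)(cod)]2 (1.5 mol %), dtbpy (3 mol %), B2pin2 (0.7 equiv), THF, 80 °C
Reagents that add atoms: bis(pinacolato)diboron, CC1(C)OB(OC1(C)C)B1OC(C)(C)C(C)(C)O1
Why: Ir-catalysed C–H borylation is sterically controlled, and C4 is the only C–H of this 1,2,3-trisubstituted arene with no ortho substituent, so the future depside oxygen site is set regiospecifically.

**Step 12**
Reactants: 13, aryl boronate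
Product: 14, methyl 4-bromo-2-methoxy-6-methylbenzoate
Conditions: CuBr2 (3 equiv), MeOH/H2O 1:1, 80 °C
Reagents that add atoms: copper(II) bromide, Br[Cu]Br
Why: Copper-mediated ipso-bromodeboronation of an aryl pinacolboronate (borylation/halogenation sequence).

**Step 13**
Reactants: 14, methyl ester
Product: 15, 4-bromo-2-methoxy-6-methylbenzoic acid
Conditions: KOH (5 equiv), DMSO/H2O 4:1, 80 °C; 1 M HCl
Reagents that add atoms: potassium hydroxide, [K+].[OH-]
Why: Saponification of a hindered methyl ester; the aryl bromide, activated only by a twisted ester, is not displaced.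

### Assembly

**Step 14**
Reactants: 15, ring-B bromo acid; 4, benzyl orsellinate
Product: 16, benzyl 4-[(4-bromo-2-methoxy-6-methylbenzoyl)oxy]-2-hydroxy-6-methylbenzoate
Conditions: (CF3CO)2O (3 equiv), toluene, rt; aq. NaHCO3 work-up
Reagents that add atoms: none
Why: Mixed-anhydride (TFAA) depside esterification; the chelated 2-OH of 4 is unreactive, so only the 4-OH is acylated.

**Step 15**
Reactants: 8, ring-A acid (1.5 equiv); 16, aryl bromide
Product: 17, benzyl 2-hydroxy-4-[(2-methoxy-6-methyl-4-{[3,4,6-tris(benzyloxy)-2-methylbenzoyl]oxy}benzoyl)oxy]-6-methylbenzoate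
Conditions: NiBr2·glyme (10 mol %), dtbbpy (10 mol %), Ir(ppy)3 (2 mol %), t-BuNH(i-Pr) (2 equiv), DMF (0.1 M), degassed, 450 nm LEDs, 25 °C
Reagents that add atoms: none
Why: Proposed new method: Ni(0)/dtbbpy adds oxidatively into the unhindered C4–Br of 16, the carboxylate of 8 replaces bromide on Ni(II), and triplet energy transfer from excited Ir(ppy)3 triggers C(aryl)–O reductive elimination; the di-ortho substitution that blocks acyl substitution at the carbonyl of 8 is remote from the reacting oxygen, and the hindered amine base cannot aminolyse the existing ester or usefully deprotonate the chelated 2-OH. The closest known reaction is the Ni/photosensitiser esterification of simple aryl bromides with carboxylic acids, not yet shown for di-ortho-substituted polyoxygenated benzoic acids or for depside bromides with a free salicylate OH.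

**Step 16**
Reactants: 17, tetrabenzyl tridepside
Product: 18, target
Conditions: H2 (1 atm), 10 % Pd/C, EtOAc/THF, rt
Reagents that add atoms: none
Why: Hydrogenolysis removes the three benzyl ethers and the benzyl ester together; the two depside esters and the aryl methyl ether are untouched, and rt avoids decarboxylation of the salicylic acid terminus.

## Compound list

1 | methyl acetoacetate | COC(=O)CC(C)=O | starting material
2 | methyl orsellinate | COC(=O)c1c(C)cc(O)cc1O | intermediate
3 | orsellinic acid | Cc1cc(O)cc(O)c1C(=O)O | intermediate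
4 | benzyl orsellinate | Cc1cc(O)cc(O)c1C(=O)OCc1ccccc1 | intermediate
5 | benzyl 2,4-bis(benzyloxy)-6-methylbenzoate | Cc1cc(OCc2ccccc2)cc(OCc2ccccc2)c1C(=O)OCc1ccccc1 | intermediate
6 | benzyl 4,6-bis(benzyloxy)-3-bromo-2-methylbenzoate | Cc1c(Br)c(OCc2ccccc2)cc(OCc2ccccc2)c1C(=O)OCc1ccccc1 | intermediate
7 | benzyl 3,4,6-tris(benzyloxy)-2-methylbenzoate | Cc1c(OCc2ccccc2)c(OCc2ccccc2)cc(OCc2ccccc2)c1C(=O)OCc1ccccc1 | intermediate
8 | 3,4,6-tris(benzyloxy)-2-methylbenzoic acid | Cc1c(OCc2ccccc2)c(OCc2ccccc2)cc(OCc2ccccc2)c1C(=O)O | intermediate
9 | (E)-crotonaldehyde | C/C=C/C=O | starting material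
10 | methyl 6-methyl-2-oxocyclohex-3-ene-1-carboxylate (racemic, diastereomer mixture) | COC(=O)C1C(C)CC=CC1=O | intermediate
11 | methyl 2-hydroxy-6-methylbenzoate | COC(=O)c1c(C)cccc1O | intermediate
12 | methyl 2-methoxy-6-methylbenzoate | COC(=O)c1c(C)cccc1OC | intermediate
13 | methyl 2-methoxy-6-methyl-4-(pinacolboryl)benzoate | COC(=O)c1c(C)cc(cc1OC)B1OC(C)(C)C(C)(C)O1 | intermediate
14 | methyl 4-bromo-2-methoxy-6-methylbenzoate | COC(=O)c1c(C)cc(Br)cc1OC | intermediate
15 | 4-bromo-2-methoxy-6-methylbenzoic acid | COc1cc(Br)cc(C)c1C(=O)O | intermediate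
16 | benzyl 4-[(4-bromo-2-methoxy-6-methylbenzoyl)oxy]-2-hydroxy-6-methylbenzoate | COc1cc(Br)cc(C)c1C(=O)Oc1cc(C)c(C(=O)OCc2ccccc2)c(O)c1 | intermediate
17 | tetrabenzyl-protected tridepside | COc1cc(OC(=O)c2c(OCc3ccccc3)cc(OCc3ccccc3)c(OCc3ccccc3)c2C)cc(C)c1C(=O)Oc1cc(C)c(C(=O)OCc2ccccc2)c(O)c1 | intermediate
18 | target | COc1cc(OC(=O)c2c(O)cc(O)c(O)c2C)cc(C)c1C(=O)Oc1cc(C)c(C(=O)O)c(O)c1 | target

## Step count

Total steps: 16.
Longest linear sequence: 9 (steps 8 → 9 → 10 → 11 → 12 → 13 → 14 → 15 → 16). The ring-A branch is 8 steps (1, 2, 4, 5, 6, 7, 15, 16) and the ring-C branch is 6 (1, 2, 3, 14, 15, 16).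

## Steps most likely to fail

1. **Step 15 (proposed new Ni/photosensitised depside O-arylation).** Risks: the twisted para-ester only weakly activates the bromide, and the free salicylate OH of ring C may chelate Ni. Fallback with known chemistry: convert 16 to its ring-B phenol by Miyaura borylation (Pd(dppf)Cl2, B2pin2, KOAc) and NaBO3 oxidation, then acylate that non-chelated 4-OH with acid 8 under the TFAA/toluene conditions of step 14. This gives the same 17 by classical acyl transfer.

2. **Step 6 (Pd-catalysed hydroxylation of a di-ortho-substituted, electron-rich bromide).** Risks: slow oxidative addition, hydrodebromination, and oxidation of the electron-rich phenoxide. Fallback: drop the halide route and put the C5 oxygen on the free phenol by Elbs persulfate oxidation of 2 (K2S2O8, aq. NaOH, then acid hydrolysis of the aryl sulfate; para to the 2-OH). Perbenzylation and KOH/DMSO saponification then give 8. This also covers a poor C5/C3 ratio in step 5.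

3. **Step 1 (one-pot dianion self-condensation).** Risk: capricious, moderate yield, and it feeds two of the three rings. Fallback: the two-component route from methyl acetoacetate and methyl crotonate (NaOMe, Michael–Claisen) to methyl dihydroorsellinate, then aromatisation by bromination/dehydrobromination and hydrogenolytic debromination to 2.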